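## Retrosynthetic overview

1. The target acid 17 comes from N-acyl oxazolidinone 15 by hydrolysis; 15 comes from acyclic iodo alkenyl peroxide 14 by a 6-exo radical cyclisation that closes the 1,2-dioxane (the only ring of the target) through the C3–C4 bond and sets C3 and Cα in the same operation.
2. Enabling feature: ring carbon C3 is both the peroxide-bearing carbon (O2–C3) and the β-carbon of the propanoic acid (C3–Cα–C1=O). At the enoate level (C3=Cα) it accepts a primary radical at C4, which lies γ to the quaternary peroxide carbon C6; the O1–O2 bond is the tether.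
3. 14 comes from tertiary hydroperoxide 9 and acetal 12 by peroxyacetalisation and loss of methanol.
4. C6: (S)-hydroperoxide from perhydrolysis (inversion) of (R)-oxetane 5, made from the 1,3-diol of the Sharpless epoxide of geranylgeraniol, which supplies C4–C6, the C6 methyl and the whole polyene chain.
5. Ring order: oxirane (step 1, temporary), oxetane (step 4, temporary), 1,2-dioxane (step 12).

Key step: step 12

Assumption: the (3aS,8aR) antipode of the bis(oxazoline) ligand is taken to open the C3 face that leads to 3S; should a model cyclisation show the opposite sense, the (3aR,8aS) ligand is used with no other change.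

## Route

Step 1
Reactants: 1 (2E,6E,10E)-geranylgeraniol
Product: 2 [(2R,3R)-3-methyl-3-[(3E,7E)-4,8,12-trimethyltrideca-3,7,11-trien-1-yl]oxiran-2-yl]methanol
Conditions: Ti(OiPr)4 (10 mol %), D-(−)-diethyl tartrate (12 mol %), t-BuOOH, 4 Å MS, CH2Cl2, −20 °C
Reagents that add atoms: tert-butyl hydroperoxide, CC(C)(C)OO
Why: Sharpless asymmetric epoxidation, in which the allylic hydroxyl directs the titanium–tartrate–peroxide complex to the C2=C3 alkene only and D-(−)-tartrate delivers oxygen to the face that should give the 2R,3R epoxide (both centres by reagent control).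

Step 2
Reactants: 2 the (2R,3R)-epoxy alcohol
Product: 3 (3R,6E,10E)-3,7,11,15-tetramethylhexadeca-6,10,14-triene-1,3-diol
Conditions: NaAlH2(OCH2CH2OMe)2 (Red-Al), THF, 0 °C; aq. NaOH work-up
Reagents that add atoms: none
Why: Hydroxyl-directed intramolecular hydride delivery from the alkoxyaluminate opens the 2,3-epoxy alcohol at C2 (regioselective Red-Al reduction to a 1,3-diol), so the tertiary C–O bond and its R configuration are untouched.

Step 3
Reactants: 3 the (R)-1,3-diol
Product: 4 (3R,6E,10E)-3-hydroxy-3,7,11,15-tetramethylhexadeca-6,10,14-trien-1-yl 4-methylbenzenesulfonate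
Conditions: TsCl, Et3N, DMAP (cat.), CH2Cl2, 0 °C
Reagents that add atoms: p-toluenesulfonyl chloride, Cc1ccc(cc1)S(Cl)(=O)=O
Why: Selective sulfonylation of the primary over the tertiary hydroxyl on steric grounds; no stereocentre is touched.

Step 4
Reactants: 4 the primary tosylate
Product: 5 (2R)-2-methyl-2-[(3E,7E)-4,8,12-trimethyltrideca-3,7,11-trien-1-yl]oxetane
Conditions: KOtBu, THF, 0 °C to rt
Reagents that add atoms: none
Why: Intramolecular Williamson etherification (4-exo-tet) in which the tertiary alkoxide displaces the primary tosylate, so the quaternary centre keeps its configuration.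

Step 5
Reactants: 5 the (R)-oxetane
Product: 6 (3S,6E,10E)-3-hydroperoxy-3,7,11,15-tetramethylhexadeca-6,10,14-trien-1-ol
Conditions: H2O2 (anhydrous, ethereal, 5 equiv), TMSOTf (0.2 equiv), Et2O, −78 to 0 °C
Reagents that add atoms: hydrogen peroxide, OO
Why: Lewis-acid-promoted perhydrolysis of a 2,2-disubstituted oxetane, in which the silyl-activated ring is opened at the tertiary carbon by H2O2 in an SN2-like ion-pair process with inversion, turning the R oxetane into the S tertiary hydroperoxide (C6 of the target).

Step 6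
Reactants: 6 the hydroperoxy alcohol
Product: 7 (3S,6E,10E)-3-[(2-methoxypropan-2-yl)peroxy]-3,7,11,15-tetramethylhexadeca-6,10,14-trien-1-ol
Conditions: 2-methoxypropene (1.1 equiv), PPTS (cat.), CH2Cl2, −20 °C
Reagents that add atoms: 2-methoxypropene, COC(C)=C
Why: Acid-catalysed perketalisation with an enol ether, in which the hydroperoxide (α-effect nucleophile) should capture the 2-methoxy-2-propyl cation faster than the primary alcohol, and any mixed ketal formed at the alcohol is lost on aqueous work-up.

Step 7
Reactants: 7 the peroxyketal alcohol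
Product: 8 (3S,6E,10E)-1-iodo-3-[(2-methoxypropan-2-yl)peroxy]-3,7,11,15-tetramethylhexadeca-6,10,14-triene
Conditions: PPh3, I2, imidazole, CH2Cl2, 0 °C (PPh3 and I2 premixed)
Reagents that add atoms: iodine, II
Why: Appel-type (Garegg–Samuelsson) iodination of the primary alcohol, with the phosphine consumed by iodine before it meets the peroxide and imidazole buffering the acid-labile peroxyketal.

Step 8
Reactants: 8 the peroxyketal iodide
Product: 9 (3S,6E,10E)-3-hydroperoxy-1-iodo-3,7,11,15-tetramethylhexadeca-6,10,14-triene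
Conditions: AcOH/THF/H2O (4:2:1), rt
Reagents that add atoms: none
Why: Mild aqueous acid hydrolysis of the 2-methoxy-2-propyl peroxyketal frees the hydroperoxide, and without base the 3-hydroperoxy iodide should not close to a 1,2-dioxolane.

Step 9
Reactants: 10 3-propanoyl-1,3-oxazolidin-2-one
Product: 12 3-(3,3-dimethoxy-2-methylpropanoyl)-1,3-oxazolidin-2-one (racemic), via trichlorotitanium enolate 11 (not isolated)
Conditions: TiCl4, i-Pr2NEt, CH2Cl2, 0 °C; then HC(OMe)3, 0 °C
Reagents that add atoms: trimethyl orthoformate, COC(OC)OC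
Why: Soft enolisation of the imide to its (Z)-titanium enolate and alkylation by the dimethoxycarbenium ion from the orthoester (titanium-enolate orthoformate alkylation); the new α-centre is racemic, which is irrelevant because it becomes sp2 in step 11.

Step 10
Reactants: 9 the hydroperoxy iodide; 12 the imide acetal
Product: 13 3-[3-{[(3S,6E,10E)-1-iodo-3,7,11,15-tetramethylhexadeca-6,10,14-trien-3-yl]peroxy}-3-methoxy-2-methylpropanoyl]-1,3-oxazolidin-2-one (mixture at the acetal carbon and at C2 of the propanoyl unit)
Conditions: CSA (10 mol %), 4 Å MS, CH2Cl2, 0 °C to rt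
Reagents that add atoms: none
Why: Acid-catalysed transacetalisation of a dimethyl acetal with a hydroperoxide gives the mixed monoperoxyacetal (methanol trapped by the sieves); the two new centres form as a mixture and are erased in step 11.

Step 11
Reactants: 13 the mixed peroxyacetal
Product: 14 3-[(2E)-3-{[(3S,6E,10E)-1-iodo-3,7,11,15-tetramethylhexadeca-6,10,14-trien-3-yl]peroxy}-2-methylprop-2-enoyl]-1,3-oxazolidin-2-one
Conditions: TMSOTf, i-Pr2NEt, CH2Cl2, −78 to −30 °C; cold work-up, used at once
Reagents that add atoms: none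
Why: Silyl-triflate ionisation of the more basic methoxy group gives a peroxycarbenium ion that loses its acidic α-proton to the amine (acetal-to-enol-ether elimination), which should give the more stable (E)-β-peroxyacryloyl imide, a push–pull alkenyl peroxide that is kept cold and not stored.

Step 12
Reactants: 14 the iodo alkenyl peroxide
Product: 15 3-[(2S)-2-[(3S,6S)-6-methyl-6-[(3E,7E)-4,8,12-trimethyltrideca-3,7,11-trien-1-yl]-1,2-dioxan-3-yl]propanoyl]-1,3-oxazolidin-2-one
Conditions: Mg(NTf2)2 (1.1 equiv), (3aS,8aR)-cyclopropylidene-bis(indano-oxazoline) ligand (1.1 equiv), Bu3SnH (1.5 equiv), Et3B (0.3 equiv), air, CH2Cl2, −78 °C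
Reagents that add atoms: none
Why: Proposed new method: Et3B/O2 starts a chain in which Bu3Sn• abstracts iodine from C4, the primary C4 radical adds 6-exo-trig to C3, the β-carbon of the magnesium-chelated (E)-β-peroxy-α-methylacryloyl imide, through a chair-like transition state with the O1–O2 bond as tether, and the resulting α-acyl radical at Cα abstracts hydrogen from Bu3SnH. The closest known reaction types are the 6-exo radical cyclisation of β-alkoxyacrylates to 2,6-disubstituted tetrahydropyrans and the chiral-Lewis-acid-mediated radical conjugate addition/hydrogen-atom transfer to β-acyloxy-α-methylacryloyl imides that gives anti-propionate aldols; new are the peroxide tether and the peroxy substituent on the acceptor. C3 is set by reagent control: the quaternary C6 carries CH3 and a CH2R chain of almost equal size, so the substrate prefers neither chair and the bis(oxazoline)–magnesium complex bound to both imide carbonyls decides which face of C3 is open. Cα is set by hydrogen-atom transfer to the chelated radical (1,2-induction from C3, exocyclic-radical effect), which should give the required 2,3-anti pair. The 6-exo addition must outrun reduction of the C4 radical, its 6-exo attack on the nearest chain alkene and 1,5-hydrogen shift, which the LUMO-lowered, polarity-matched chelated acceptor should secure at −78 °C. Hydrogen transfer must also outrun 3-exo attack of the Cα radical on the O–O bond (epoxide formation), which is disfavoured at −78 °C and by the polarity mismatch between the electrophilic magnesium-bound α-acyl radical and the peroxide, whereas the hydridic Sn–H bond is matched.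

Step 13
Reactants: 15 the cyclised imide
Product: 17 (2S)-2-[(3S,6S)-6-methyl-6-[(3E,7E)-4,8,12-trimethyltrideca-3,7,11-trien-1-yl]-1,2-dioxan-3-yl]propanoic acid (target), via peroxy acid 16 (not isolated)
Conditions: LiOH, H2O2 (30% aq.), THF/H2O (3:1), 0 °C; aq. Na2SO3; aq. HCl to pH 3
Reagents that add atoms: hydrogen peroxide, OO
Why: Hydroperoxide-anion cleavage of the N-acyl oxazolidinone at the exocyclic carbonyl followed by sulfite reduction of the percarboxylate; the weakly basic nucleophile at 0 °C should avoid epimerisation at Cα and β-elimination of the ring peroxide, and a dialkyl peroxide is inert to sulfite.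

## Compound list

1 | (2E,6E,10E)-3,7,11,15-tetramethylhexadeca-2,6,10,14-tetraen-1-ol (geranylgeraniol) | CC(C)=CCC/C(C)=C/CC/C(C)=C/CC/C(C)=C/CO | starting material
2 | [(2R,3R)-3-methyl-3-[(3E,7E)-4,8,12-trimethyltrideca-3,7,11-trien-1-yl]oxiran-2-yl]methanol | CC(C)=CCC/C(C)=C/CC/C(C)=C/CC[C@@]1(C)O[C@@H]1CO | intermediate
3 | (3R,6E,10E)-3,7,11,15-tetramethylhexadeca-6,10,14-triene-1,3-diol | CC(C)=CCC/C(C)=C/CC/C(C)=C/CC[C@](O)(C)CCO | intermediate
4 | (3R,6E,10E)-3-hydroxy-3,7,11,15-tetramethylhexadeca-6,10,14-trien-1-yl 4-methylbenzenesulfonate | CC(C)=CCC/C(C)=C/CC/C(C)=C/CC[C@](O)(C)CCOS(=O)(=O)c1ccc(C)cc1 | intermediate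
5 | (2R)-2-methyl-2-[(3E,7E)-4,8,12-trimethyltrideca-3,7,11-trien-1-yl]oxetane | CC(C)=CCC/C(C)=C/CC/C(C)=C/CC[C@]1(C)CCO1 | intermediate
6 | (3S,6E,10E)-3-hydroperoxy-3,7,11,15-tetramethylhexadeca-6,10,14-trien-1-ol | CC(C)=CCC/C(C)=C/CC/C(C)=C/CC[C@@](OO)(C)CCO | intermediate
7 | (3S,6E,10E)-3-[(2-methoxypropan-2-yl)peroxy]-3,7,11,15-tetramethylhexadeca-6,10,14-trien-1-ol | CC(C)=CCC/C(C)=C/CC/C(C)=C/CC[C@@](OOC(C)(C)OC)(C)CCO | intermediate
8 | (3S,6E,10E)-1-iodo-3-[(2-methoxypropan-2-yl)peroxy]-3,7,11,15-tetramethylhexadeca-6,10,14-triene | CC(C)=CCC/C(C)=C/CC/C(C)=C/CC[C@@](OOC(C)(C)OC)(C)CCI | intermediate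
9 | (3S,6E,10E)-3-hydroperoxy-1-iodo-3,7,11,15-tetramethylhexadeca-6,10,14-triene | CC(C)=CCC/C(C)=C/CC/C(C)=C/CC[C@@](OO)(C)CCI | intermediate
10 | 3-propanoyl-1,3-oxazolidin-2-one | CCC(=O)N1CCOC1=O | starting material
11 | trichlorotitanium (Z)-enolate of 10 (not isolated) | C/C=C(\O[Ti](Cl)(Cl)Cl)N1CCOC1=O | intermediate
12 | 3-(3,3-dimethoxy-2-methylpropanoyl)-1,3-oxazolidin-2-one (racemic) | COC(OC)C(C)C(=O)N1CCOC1=O | intermediate
13 | 3-[3-{[(3S,6E,10E)-1-iodo-3,7,11,15-tetramethylhexadeca-6,10,14-trien-3-yl]peroxy}-3-methoxy-2-methylpropanoyl]-1,3-oxazolidin-2-one (diastereomer mixture) | CC(C)=CCC/C(C)=C/CC/C(C)=C/CC[C@@](OOC(OC)C(C)C(=O)N1CCOC1=O)(C)CCI | intermediate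
14 | 3-[(2E)-3-{[(3S,6E,10E)-1-iodo-3,7,11,15-tetramethylhexadeca-6,10,14-trien-3-yl]peroxy}-2-methylprop-2-enoyl]-1,3-oxazolidin-2-one | CC(C)=CCC/C(C)=C/CC/C(C)=C/CC[C@@](OO/C=C(\C)C(=O)N1CCOC1=O)(C)CCI | intermediate
15 | 3-[(2S)-2-[(3S,6S)-6-methyl-6-[(3E,7E)-4,8,12-trimethyltrideca-3,7,11-trien-1-yl]-1,2-dioxan-3-yl]propanoyl]-1,3-oxazolidin-2-one | CC(C)=CCC/C(C)=C/CC/C(C)=C/CC[C@@]1(C)CC[C@@H]([C@H](C)C(=O)N2CCOC2=O)OO1 | intermediate
16 | (2S)-2-[(3S,6S)-6-methyl-6-[(3E,7E)-4,8,12-trimethyltrideca-3,7,11-trien-1-yl]-1,2-dioxan-3-yl]propaneperoxoic acid (lithium salt in the flask, not isolated) | CC(C)=CCC/C(C)=C/CC/C(C)=C/CC[C@@]1(C)CC[C@@H]([C@H](C)C(=O)OO)OO1 | intermediate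
17 | (2S)-2-[(3S,6S)-6-methyl-6-[(3E,7E)-4,8,12-trimethyltrideca-3,7,11-trien-1-yl]-1,2-dioxan-3-yl]propanoic acid | CC(C)=CCC/C(C)=C/CC/C(C)=C/CC[C@@]1(C)CC[C@@H]([C@H](C)C(=O)O)OO1 | target

## Step count and risks

Total step count: 13. Longest linear sequence: 12 (steps 1–8 and 10–13).

Steps most likely to fail:

1. Step 12 (proposed new method). What may go wrong: homolysis of the weak alkenyl O–O bond before the chain starts; 3-exo attack of the Cα radical on the peroxide, with ring opening to a glycidic imide; reduction of the C4 radical before it cyclises; or poor facial discrimination at C3, since the substrate offers no bias of its own. The fallback uses known chemistry and changes the approach: the ring is closed through a C–O bond and the side chain is attached by peroxycarbenium alkylation. It sets out from 7. Dess–Martin periodinane with NaHCO3 gives (3S,6E,10E)-3-[(2-methoxypropan-2-yl)peroxy]-3,7,11,15-tetramethylhexadeca-6,10,14-trienal F1. Wittig reaction with Ph3P=CHOMe (from the phosphonium chloride and KN(SiMe3)2, THF, −78 °C) gives (4S,7E,11E)-1-methoxy-4-[(2-methoxypropan-2-yl)peroxy]-4,8,12,16-tetramethylheptadeca-1,7,11,15-tetraene F2. PPTS in methanol removes the peroxyketal, and the freed hydroperoxide adds 6-exo to the protonated enol ether to give (6S)-3-methoxy-6-methyl-6-[(3E,7E)-4,8,12-trimethyltrideca-3,7,11-trien-1-yl]-1,2-dioxane F3. TMSOTf-mediated substitution with 1-methoxy-1-(trimethylsilyloxy)prop-1-ene (CH2Cl2, −78 °C) gives methyl (2S)-2-[(3S,6S)-6-methyl-6-[(3E,7E)-4,8,12-trimethyltrideca-3,7,11-trien-1-yl]-1,2-dioxan-3-yl]propanoate F4 together with its C3/Cα diastereomers, from which it would be separated by HPLC. LiOH in THF/H2O brings the sequence back to the route at 17.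

2. Step 11. What may go wrong: ionisation at the peroxy oxygen, with expulsion of hydroperoxide 9 instead of methanol, or O–O homolysis of the alkenyl peroxide on warming or isolation. The fallback changes the approach from Lewis-acid ionisation of a peroxyacetal to base-mediated elimination from a perhemiacetal. It sets out from 9 and 12. Aqueous CF3CO2H hydrolyses 12 to 3-(2-methyl-3-oxopropanoyl)-1,3-oxazolidin-2-one F5. Hydroperoxide 9 adds to the formyl group (CH2Cl2, MgSO4, 0 °C) to give 3-[3-hydroxy-3-{[(3S,6E,10E)-1-iodo-3,7,11,15-tetramethylhexadeca-6,10,14-trien-3-yl]peroxy}-2-methylpropanoyl]-1,3-oxazolidin-2-one F6. Mesylation and E1cB loss of the sulfonate (MsCl, Et3N, CH2Cl2, −40 °C) bring the sequence back to the route at 14.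

3. Step 5. What may go wrong: SN1 ionisation at the tertiary carbon competing with the SN2-like opening, which would erode the configuration at C6 and allow elimination or cation–olefin cyclisation onto the polyene. The fallback changes the activation principle from electrophilic silyl activation of the oxetane to delivery of the nucleophile from a peroxo-metal centre. It sets out from 5 and comes back at 6, using MoO2(acac)2 (cat.) with anhydrous ethereal H2O2 near neutrality. Any C6 epimer carried forward becomes a diastereomer of 15 after step 12 and would be removed there by chromatography. New compounds: none F0.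

Further compounds
F1 | step 12 | (3S,6E,10E)-3-[(2-methoxypropan-2-yl)peroxy]-3,7,11,15-tetramethylhexadeca-6,10,14-trienal | CC(C)=CCC/C(C)=C/CC/C(C)=C/CC[C@@](OOC(C)(C)OC)(C)CC=O
F2 | step 12 | (4S,7E,11E)-1-methoxy-4-[(2-methoxypropan-2-yl)peroxy]-4,8,12,16-tetramethylheptadeca-1,7,11,15-tetraene (E/Z mixture at C1=C2) | CC(C)=CCC/C(C)=C/CC/C(C)=C/CC[C@@](OOC(C)(C)OC)(C)CC=COC
F3 | step 12 | (6S)-3-methoxy-6-methyl-6-[(3E,7E)-4,8,12-trimethyltrideca-3,7,11-trien-1-yl]-1,2-dioxane (C3 anomers) | CC(C)=CCC/C(C)=C/CC/C(C)=C/CC[C@@]1(C)CCC(OC)OO1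
F4 | step 12 | methyl (2S)-2-[(3S,6S)-6-methyl-6-[(3E,7E)-4,8,12-trimethyltrideca-3,7,11-trien-1-yl]-1,2-dioxan-3-yl]propanoate | CC(C)=CCC/C(C)=C/CC/C(C)=C/CC[C@@]1(C)CC[C@@H]([C@H](C)C(=O)OC)OO1
F5 | step 11 | 3-(2-methyl-3-oxopropanoyl)-1,3-oxazolidin-2-one | O=CC(C)C(=O)N1CCOC1=O
F6 | step 11 | 3-[3-hydroxy-3-{[(3S,6E,10E)-1-iodo-3,7,11,15-tetramethylhexadeca-6,10,14-trien-3-yl]peroxy}-2-methylpropanoyl]-1,3-oxazolidin-2-one | CC(C)=CCC/C(C)=C/CC/C(C)=C/CC[C@@](OOC(O)C(C)C(=O)N1CCOC1=O)(C)CCI
F0 | step 5 | none | none
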